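The capture agent is what separates east, north and the flask, whose substrate and coupling partner charges match.

| flask | substrate | coupling partner | capture agent | remark | time |
|---|---|---|---|---|---|
| east | 0.79 M | 0.474 M (fed, over 20 min) | 0.0079 M | run made earlier |  |
| north | 0.79 M | 0.474 M (fed, over 20 min) | 0.032 M | run made earlier |  |
| south | 0.79 M | 0.95 M (fed, over 20 min) | 0.0158 M | run made earlier |  |
| flask | 0.79 M | 0.474 M (fed, over 20 min) | 0.0158 M |  | 2.0 d |

| run | time / d | substrate / % | product / % |
|---|---|---|---|
| east | 0.167 | 88.4 | 1.3 |
| east | 0.500 | 85.2 | 5.7 |
| east | 0.833 | 85.1 | 6.0 |
| east | 1.25 | 85.2 | 7.1 |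
| east | 1.67 | 84.9 | 8.8 |
| east | 2.50 | 85.7 | 6.2 |
| north | 0.167 | 87.7 | 1.3 |
| north | 0.500 | 86.6 | 5.2 |
| north | 0.833 | 83.1 | 7.3 |
| north | 1.25 | 81.5 | 7.2 |
| north | 1.67 | 80.1 | 5.8 |
| north | 2.50 | 82.0 | 5.8 |
| south | 0.208 | 72.8 | 9.2 |
| south | 0.625 | 67.1 | 13.7 |
| south | 1.04 | 67.4 | 17.6 |
| south | 1.67 | 67.4 | 16.3 |
| south | 2.50 | 68.3 | 15.8 |

(standard deviation of a reading: 1 percentage point)

- the analysis behind the earlier runs scatters by 1 percentage point, standard deviation
- the reaction counts as stopped when no species that holds the substrate changes by six tenths of a point or more over the second half of the time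

1. why nothing more happens at 2.0 d, or that something still does (all of the substrate has reacted / it is still moving / forward and back rates have come level / the coupling partner has run out first)
2. share of the substrate used up at 2.0 d
3. product at 2.0 d, in percent of the substrate charged
4. intermediate A at 2.0 d, in percent of the substrate charged
5. intermediate B at 2.0 d, in percent of the substrate charged

The readings form a ladder. The feed comes first, ending at 20 min. The substrate follows: by 0.167 d east holds 88.4% substrate but 1.3% product, so the rest of the loss sits in species we cannot read. Product comes next, reaching 6.0% in east at 0.833 d. Slower still, north's substrate sinks from 86.6% at 0.500 d to 81.5% at 1.25 d, which is before 2.0 d. After that, the readings wander within their scatter.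

So we replace each tail by its mean over the last 3 readings, which carries about 0.58 percentage points of error. East has used 14.7% of its substrate and north 18.8%. South, with twice east's partner and twice its capture agent, holds 67.7% substrate, less than east's 85.3%. A plateau that shifts with the charges, with substrate left, reads as a balance.

Capture agent over substrate, as charged, is 2.00% in the flask; we call this fraction the capture share. We assume each capture agent removes one substrate for good, on top of a balance pool that is the same at these substrate and partner charges. East's share is 1.00% and north's 4.05%. Their shares differ by 3.0 points and their conversions by 4.1 points, a gap that carries about 0.82 points of error. Subtracting each share and averaging gives a pool of 14.2%. Our reckoning for the flask is therefore 16.2% conversion, at a balance.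

The forecast said forward and back rates have come level, with conversion 16.5%, product 7%, intermediate A 7.5% and intermediate B 2%, on the ground that “Extra capture agent raises conversion about one-for-one”.

The flask gives forward and back rates have come level, with conversion 16.4%, product 6.44%, intermediate A 5.24% and intermediate B 2.70%.

    intermediate B ⇌ product (K = 2.40, k = 0.240 h⁻¹)
    substrate + coupling partner ⇌ intermediate A (K = 0.230 M⁻¹, k = 1.20 M⁻¹ h⁻¹)
    coupling partner + intermediate A ⇌ intermediate B (K = 1.90 M⁻¹, k = 0.800 M⁻¹ h⁻¹)
    capture agent + intermediate A → trapped intermediate (k = 3.50 M⁻¹ h⁻¹)

At 2.00 d the flask's capture agent, the limiting reagent of this irreversible exit, is down to 0.0578% of its charge. Its trapped intermediate stands at 2.00% of the substrate charged, matching the capture share of 2.00%. Conversion less that share leaves 14.4% in the flask's pool.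

A neighbour flask charged with 0.0040 M capture agent has a capture share of 0.506%, so our pool predicts 14.7% conversion. It gives 15.4%, with 0.506% trapped intermediate.

The numbers in the tables were generated by integration from invented constants; scatter was added.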